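Beside our flask stands a neighbour with 2.50 equiv of scavenger in place of 1.50 equiv, and we ask first whether that extra scavenger can matter.

substrate 0.16 M; reagent 1.50 equiv; base 0.300 equiv; scavenger 1.50 equiv; time 10 d

    substrate + reagent + released group → target + 2 released group (k1 = 7.8 L² mol⁻² h⁻¹)
    substrate + reagent → target + released group (k2 = 4.0 × 10⁻⁴ L mol⁻¹ h⁻¹)
    base + released group ⇌ salt, settled at all times (K3 = 28000 L mol⁻¹)
    reagent + released group ⇌ idle adduct, settled at all times (K4 = 8.3 L mol⁻¹)
    scavenger + released group → scavenged by-product (k5 = 92 L mol⁻¹ h⁻¹)
    2 substrate → self-condensation product (k6 = 3.9 L mol⁻¹ h⁻¹)

- a species is counted by the substrate in it: one self-condensation product counts as two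
- amounts and yields of released group count idle adduct too
- for a step with 2 of a species take k times the square, and two of it per event
- run time (flask): 10 d

- part of the substrate that has reacted at 10 d
- share of the unused reagent that is free and not bound as idle adduct, at 10 d

The concentration to watch for the order of the substrate's loss in our flask is that of free released group: the autocatalytic step takes substrate in proportion to it, and self-condensation takes substrate without it. The autocatalytic step and the scavenger are both first-order in free released group, so the ratio of gain to loss does not contain that concentration. At the charge of our flask, k1 times substrate and reagent over k5 times scavenger is 0.0136, so we expect the chain to die.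

The uncatalysed step, pseudo-first-order in substrate, gives substrate a half-life of 300 d with the reagent as charged. The quantity we carry is the second-order half-life, one over twice k6 times the starting substrate, 0.801 h. Since the uncatalysed half-life is far longer than this one, we reckon with self-condensation: the part of substrate left after a time is this half-life over itself plus that time, which at 10 d gives 0.333 %, so 99.7 % has reacted.

The weak link is that self-condensation per substrate fades as substrate falls, while the uncatalysed step per substrate goes with the reagent, which is charged in excess. At 10 d, per substrate, self-condensation still runs 43.3 times as fast, so the link holds.

Along that curve the uncatalysed step releases about 7.02 × 10⁻⁵ M up to 10 d. Even if that stood free, it would bind about 0.0583 % of the reagent.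

The forecast gave 99.7 % reacted and 100 % free, on the ground that “the autocatalysis never ignites”. The flask gives 99.7 % and 100 %.

Left ten times as long, the flask still moves. Its substrate stands at 0.329 % at 10.0 d and 0.0297 % at 100 d, where the carried half-life gives 0.0334 %, and the reacted part stands at >99.9 %. The half-life contains no scavenger, and the neighbour flask holds 0.33 % of its substrate at 10.0 d. Over the longer time the flask's self-condensation product moves from 99.6 % to 99.9 %, and its target from 0.0438 % to 0.0607 %.

The constants are invented; what happens was integrated by code.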